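The earlier runs and the new flask are calculated for an exercise; the scatter is artificial.

Start from ochre, where 30.0 min reads D 46 % and G 10 %, so D/G reads 4.60. One Q separates G from D, so set that ratio against free Q. Count Q with 4 per D, 3 per G and, as my assumption, 1 per unseen X-derived molecule. That count puts [Q] in ochre at an estimated 18.4 mM. Dividing gives the quotient [D]/([G][Q]), the reaction quotient of Q + G to D at that time, as a reading of 250 M⁻¹.

all flasks: X 0.020 M

|  | Q | remark | time |
|---|---|---|---|
| violet | 0.67 equiv | run made earlier |  |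
| ochre | 3.5 equiv | run made earlier |  |
| birch | 0.800 equiv |  | 1.0 h |
| oak | 2.00 equiv |  | 1.0 h |
| alder | 4.00 equiv |  | 1.0 h |

- violet (time / min: G / %, D / %): 2.50: 0, 0; 4.00: 1, 3; 6.00: 0, 0; 8.00: 2, 0; 12.0: 2, 0; 20.0: 0, 0; 30.0: 6, 0
- ochre (time / min: G / %, D / %): 4.00: 7, 0; 8.00: 6, 13; 12.0: 10, 22; 15.0: 9, 26; 20.0: 9, 31; 25.0: 7, 40; 30.0: 10, 46

(each reading ± 1.5 percentage points)

- the earlier runs were read with a standard deviation of 1.5 percentage points
- a reading or a percentage of D counts all its forms, free or not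

- G at the end, in percent of the X charged, for each flask in turn (birch, oak, alder)

For alder, freeze [Q] at ochre's value and keep the quotient, hence the same D/G. The same Q count, solved for G with alder's charge, gives my estimate of 13.2 %. Treat that as high, for ochre's D was still climbing, from 40 % to 46 %.

The forecast gives 7 %, 14 % and 6 % for birch, oak and alder, and differs from my alder figure: “G is fading as feed declines”.

The flasks give G of 2.67 % in birch, 10.2 % in oak and 6.19 % in alder.

    Q + J → G (k = 0.0380 M⁻¹ s⁻¹)
    L → E (k = 0.00327 s⁻¹)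
    Z ⇌ D, rate k3*(cs3 - [D]) while solid is left; crystals form when [D] > cs3 (solubility = 16.0 mM, k = 0.145 s⁻¹)
    X + Q → L (k = 0.0606 M⁻¹ s⁻¹)
    Q + L → J (k = 0.194 M⁻¹ s⁻¹)
    Q + G ⇌ D (K = 740 M⁻¹, k = 0.132 M⁻¹ s⁻¹)

Alder's 6.19 % lies below my 13.2 %. At 1.00 h alder holds [Q] of 17.7 mM, close to the 18.4 mM of my count for ochre, but alder's D/G has reached 10.5, above the 4.60 read in ochre at 30.0 min. Apply the quotient at 0.500 h instead, matching ochre's reading time. It asks for D/G of 5.66 in alder, which stands at 7.08. In oak at 0.500 h it asks for 1.78, and oak stands at 1.69.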